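**Plan**
- The target is a (3S)-isoflavan in which rings A and B are both 2-prenylresorcinol units. Retrosynthesis removes first the three MOM ethers, then the two prenyl C–C bonds at C8 and C3′ (each between two oxygens), then the C3–H/C4–H pair, and last, in one cut, C2–C3 and C4–C4a.
- The feature that allows the double cut: in the pyran ring, the O1–C2H2 carbon and C4a sit 1,4 to each other on ring A (an O–CH2–SnBu3 group ortho to C–I), and the C3–C4 unit carries only ring B, so it can be a terminal arylalkyne.
- Forward: ring B alkyne (steps 1–2) and ring A iodide/stannane (steps 3–4) are joined by a Pd-catalysed annulation that closes the pyran ring (ring C) as an isoflav-3-ene (step 5).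
- The only stereocentre, C3, comes from iridium-catalysed asymmetric hydrogenation of the achiral C3=C4 bond (step 6).
- The prenyl groups come afterwards, because that hydrogenation would reduce them; double directed ortho-lithiation/prenylation (step 7) and MOM removal (step 8) finish the route.

Key step: step 5

Remark: the (R)-ligand in step 6 is assumed to give the (3S)-chroman; if the first run shows the opposite sense, the mirror-image ligand is used. 4-Iodoresorcinol, tributyl(iodomethyl)stannane and dimethyl (1-diazo-2-oxopropyl)phosphonate are taken as purchasable.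

Step 1
Reactants: 1 2,4-dihydroxybenzaldehyde
Product: 2 2,4-bis(methoxymethoxy)benzaldehyde
Conditions: MOMCl (3 equiv), i-Pr2NEt (4 equiv), CH2Cl2, 0 °C to reflux
Reagents that add atoms: chloromethyl methyl ether, COCCl
Why: Williamson-type O-alkylation of both phenols by the reactive α-chloro ether; excess reagent and warming should carry the hydrogen-bonded ortho-hydroxyl through as well.

Step 2
Reactants: 2 2,4-bis(methoxymethoxy)benzaldehyde
Product: 4 1-ethynyl-2,4-bis(methoxymethoxy)benzene, via diazoalkene 3 (not isolated)
Conditions: dimethyl (1-diazo-2-oxopropyl)phosphonate, K2CO3, MeOH, 0 °C to rt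
Reagents that add atoms: dimethyl (1-diazo-2-oxopropyl)phosphonate, CC(=O)C(=[N+]=[N-])P(=O)(OC)OC
Why: Seyferth–Gilbert homologation in the Ohira–Bestmann variant: the diazomethylphosphonate anion olefinates the aldehyde to diazoalkene 3, which loses N2 and gives the terminal alkyne by 1,2-hydrogen shift, under mild base that leaves aryl MOM ethers intact.

Step 3
Reactants: 5 4-iodobenzene-1,3-diol (4-iodoresorcinol)
Product: 6 2-iodo-5-(methoxymethoxy)phenol
Conditions: MOMCl (1.0 equiv), i-Pr2NEt (1.2 equiv), CH2Cl2, −20 to 0 °C
Reagents that add atoms: chloromethyl methyl ether, COCCl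
Why: Site-selective mono-alkylation should go to the hydroxyl para to iodine, because the other hydroxyl is flanked by iodine, hydrogen-bonded to it and less nucleophilic; one equivalent of reagent at low temperature limits bis-protection.

Step 4
Reactants: 6 2-iodo-5-(methoxymethoxy)phenol
Product: 7 tributyl{[2-iodo-5-(methoxymethoxy)phenoxy]methyl}stannane
Conditions: Bu3SnCH2I (1.1 equiv), K2CO3, DMF, rt, dark
Reagents that add atoms: tributyl(iodomethyl)stannane, CCCC[Sn](CCCC)(CCCC)CI
Why: Williamson etherification of the remaining ortho-iodophenol with an unhindered primary iodide; SN2 at the α-stannyl carbon is fast, and K2CO3 in DMF touches neither the aryl C–I nor the C–Sn bond.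

Step 5
Reactants: 7 tributyl{[2-iodo-5-(methoxymethoxy)phenoxy]methyl}stannane; 4 1-ethynyl-2,4-bis(methoxymethoxy)benzene
Product: 10 3-[2,4-bis(methoxymethoxy)phenyl]-7-(methoxymethoxy)-2H-chromene, via alkenylpalladium iodide 8 (not isolated), via oxapalladacycle 9 (not isolated)
Conditions: Pd2(dba)3 (2.5 mol %), P(2-furyl)3 (10 mol %), DMF, 80 °C; 7 added over 4 h to 4 (1.5 equiv)
Reagents that add atoms: none
Why: Proposed new method: Zerovalent palladium inserts into the C–I bond of 7; the arylpalladium iodide adds syn across alkyne 4 with the aryl group on the unsubstituted carbon and palladium on the carbon bearing ring B (8), the α-aryloxymethyl group then passes from tin to palladium within the molecule (9), and C(sp2)–C(sp3) reductive elimination forms C2–C3 and returns zerovalent palladium. The closest known reaction types are the Larock-type carboannulation of alkynes by ortho-functionalised aryl iodides and the Stille coupling of α-alkoxymethylstannanes with alkenyl electrophiles, joined here so that the stannane is the internal terminator. The pyran ring (ring C) is closed by reductive elimination from the seven-membered palladacycle 9, a formal [4+2] annulation in which C4–C4a comes from the intermolecular insertion and C2–C3 from the ring-closing elimination. No stereocentre is formed; the cis relation of ring A and palladium left by syn addition on C3=C4 is what lets the tether reach. The step needs insertion with aryl to the terminal carbon, which the steric bias of a terminal alkyne and the preference of palladium for the aryl-substituted carbon should secure; this gives the 3-aryl pattern that a polar or radical [4+2] with an ArO–CH2 cation or radical would not give. It also needs insertion to come before tin-to-palladium transfer, which is expected because sp3 stannanes transmetalate slowly, direct closure of 7 would give a four-membered benzoxete, and slow addition of 7 to excess 4 holds down Stille coupling of 7 with itself.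

Step 6
Reactants: 10 3-[2,4-bis(methoxymethoxy)phenyl]-7-(methoxymethoxy)-2H-chromene
Product: 11 (3S)-3-[2,4-bis(methoxymethoxy)phenyl]-7-(methoxymethoxy)-3,4-dihydro-2H-chromene
Conditions: [Ir(cod)((R)-t-Bu-PHOX)][B(C6H3(CF3)2)4] (2 mol %), H2 (50 bar), CH2Cl2, rt
Reagents that add atoms: none
Why: Asymmetric hydrogenation of a trisubstituted cyclic styrene by a cationic monovalent-iridium N,P catalyst, a reaction type established for 3-aryl-2H-chromenes bearing MOM ethers; the chiral ligand differentiates the two faces of C3=C4 and so sets C3 as (S), and nothing else in 10 is reducible.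

Step 7
Reactants: 11 (3S)-3-[2,4-bis(methoxymethoxy)phenyl]-7-(methoxymethoxy)-3,4-dihydro-2H-chromene
Product: 13 (3S)-3-[2,4-bis(methoxymethoxy)-3-(3-methylbut-2-en-1-yl)phenyl]-7-(methoxymethoxy)-8-(3-methylbut-2-en-1-yl)-3,4-dihydro-2H-chromene, via dilithio species 12 (not isolated)
Conditions: n-BuLi (2.5 equiv), TMEDA (2.5 equiv), THF, 0 °C, 1.5 h; then CuBr·SMe2 (20 mol %), prenyl bromide (3 equiv), −78 °C to rt
Reagents that add atoms: 1-bromo-3-methylbut-2-ene (prenyl bromide), CC(C)=CCBr
Why: Directed ortho-metalation: C8 lies between O1 and the 7-OMOM group and C3′ between two OMOM groups, so each is the most acidic aryl C–H of its ring, and the aryl–metal centres then substitute prenyl bromide at its primary carbon under copper catalysis; the C3–H is far less acidic and should stay untouched, so the stereocentre is kept.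

Step 8
Reactants: 13 (3S)-3-[2,4-bis(methoxymethoxy)-3-(3-methylbut-2-en-1-yl)phenyl]-7-(methoxymethoxy)-8-(3-methylbut-2-en-1-yl)-3,4-dihydro-2H-chromene
Product: 14 4-[(3S)-7-hydroxy-8-(3-methylbut-2-en-1-yl)-3,4-dihydro-2H-chromen-3-yl]-2-(3-methylbut-2-en-1-yl)benzene-1,3-diol (target)
Conditions: HCl (1.25 M in MeOH), 0 °C to rt
Reagents that add atoms: none
Why: Acid-catalysed transacetalisation of the three aryl MOM ethers to dimethoxymethane; dilute acid at room temperature should stay below what protonates the prenyl double bonds (no chroman formation with the neighbouring phenols), and C3 has no path to epimerise.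

**Compound list**
1 | 2,4-dihydroxybenzaldehyde | O=Cc1ccc(O)cc1O | starting material
2 | 2,4-bis(methoxymethoxy)benzaldehyde | COCOc1ccc(C=O)c(OCOC)c1 | intermediate
3 | 1-(2-diazoethenyl)-2,4-bis(methoxymethoxy)benzene (diazoalkene) | COCOc1ccc(C=C=[N+]=[N-])c(OCOC)c1 | intermediate, not isolated
4 | 1-ethynyl-2,4-bis(methoxymethoxy)benzene | COCOc1ccc(C#C)c(OCOC)c1 | intermediate
5 | 4-iodobenzene-1,3-diol (4-iodoresorcinol) | Oc1ccc(I)c(O)c1 | starting material
6 | 2-iodo-5-(methoxymethoxy)phenol | COCOc1ccc(I)c(O)c1 | intermediate
7 | tributyl{[2-iodo-5-(methoxymethoxy)phenoxy]methyl}stannane | CCCC[Sn](CCCC)(CCCC)COc1cc(OCOC)ccc1I | intermediate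
8 | alkenylpalladium iodide from syn addition of the aryl–palladium bond to 4 (divalent palladium; ring A and Pd cis; phosphine ligands not drawn) | COCOc1ccc(/C=C(\[Pd]I)c2ccc(OCOC)cc2OCOC)c(OC[Sn](CCCC)(CCCC)CCCC)c1 | intermediate, not isolated
9 | seven-membered oxapalladacycle (divalent palladium bound to C3 and to the O–CH2 carbon; phosphine ligands not drawn) | COCOc1ccc2C=C(c3ccc(OCOC)cc3OCOC)[Pd]COc2c1 | intermediate, not isolated
10 | 3-[2,4-bis(methoxymethoxy)phenyl]-7-(methoxymethoxy)-2H-chromene | COCOc1ccc(C2=Cc3ccc(OCOC)cc3OC2)c(OCOC)c1 | intermediate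
11 | (3S)-3-[2,4-bis(methoxymethoxy)phenyl]-7-(methoxymethoxy)-3,4-dihydro-2H-chromene | COCOc1ccc([C@H]2COc3cc(OCOC)ccc3C2)c(OCOC)c1 | intermediate
12 | 8,3′-dilithio derivative of 11 | [Li]c1c(OCOC)ccc([C@H]2COc3c([Li])c(OCOC)ccc3C2)c1OCOC | intermediate, not isolated
13 | (3S)-3-[2,4-bis(methoxymethoxy)-3-(3-methylbut-2-en-1-yl)phenyl]-7-(methoxymethoxy)-8-(3-methylbut-2-en-1-yl)-3,4-dihydro-2H-chromene | CC(C)=CCc1c(OCOC)ccc([C@H]2COc3c(CC=C(C)C)c(OCOC)ccc3C2)c1OCOC | intermediate
14 | 4-[(3S)-7-hydroxy-8-(3-methylbut-2-en-1-yl)-3,4-dihydro-2H-chromen-3-yl]-2-(3-methylbut-2-en-1-yl)benzene-1,3-diol | CC(C)=CCc1c(O)ccc([C@H]2COc3c(ccc(O)c3CC=C(C)C)C2)c1O | target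

**Count and risks**
Total steps: 8. Longest linear sequence: 6 (steps 1, 2, 5, 6, 7, 8 or steps 3, 4, 5, 6, 7, 8).

Step 5. The tin-to-palladium transfer of the sp3 carbon may be too slow, so that 8 inserts a second alkyne or 7 couples with itself; insertion with the reverse orientation is the other way the step can go wrong. The fallback uses known chemistry and closes the pyran ring through O1–C2 instead. It sets out from 1, which is protected at the non-chelated 4-hydroxyl only (MOMCl, K2CO3, acetone) to give 2-hydroxy-4-(methoxymethoxy)benzaldehyde F1. Base-mediated Knoevenagel condensation and lactonisation (t-BuOK, THF) with methyl 2-[2,4-bis(methoxymethoxy)phenyl]acetate F2 (from purchased methyl 2-(2,4-dihydroxyphenyl)acetate, MOMCl, i-Pr2NEt) gives the 3-arylcoumarin 3-[2,4-bis(methoxymethoxy)phenyl]-7-(methoxymethoxy)-2H-chromen-2-one F3. Reduction with DIBAL-H opens the lactone to 2-{(Z)-2-[2,4-bis(methoxymethoxy)phenyl]-3-hydroxyprop-1-en-1-yl}-5-(methoxymethoxy)phenol F4, and Mitsunobu cyclisation (PPh3, DIAD, THF) comes back to the route at 10.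

Step 7. The second lithiation may stay incomplete, and the allylic substitution at the two crowded aryl–metal centres may run with transposition (attack at the tertiary end of the prenyl unit). The fallback sets out from 12, which is quenched with allyl bromide, an electrophile without this ambiguity, to give (3S)-3-[2,4-bis(methoxymethoxy)-3-(prop-2-en-1-yl)phenyl]-7-(methoxymethoxy)-8-(prop-2-en-1-yl)-3,4-dihydro-2H-chromene F5. Olefin cross-metathesis with 2-methylbut-2-ene (second-generation Grubbs catalyst, CH2Cl2, 40 °C) turns both allyl groups into prenyl groups and comes back at 13.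

Step 6. Facial selectivity may be poor because the ortho-OMOM group twists ring B out of the alkene plane, and the acidic iridium hydride may strip MOM groups. The fallback sets out from 10. Hydroboration–oxidation (BH3·SMe2; NaBO3) gives racemic trans-3-[2,4-bis(methoxymethoxy)phenyl]-7-(methoxymethoxy)-3,4-dihydro-2H-chromen-4-ol F6, and Dess–Martin oxidation gives 3-[2,4-bis(methoxymethoxy)phenyl]-7-(methoxymethoxy)-2,3-dihydro-4H-chromen-4-one F7, whose C3 epimerises through the enol. Asymmetric transfer hydrogenation with dynamic kinetic resolution (RuCl[(S,S)-TsDPEN](p-cymene), HCO2H/Et3N) should give cis-(3S,4S)-3-[2,4-bis(methoxymethoxy)phenyl]-7-(methoxymethoxy)-3,4-dihydro-2H-chromen-4-ol F8. Hydrogenolysis of the benzylic C4–O bond (H2, Pd/C, EtOH) comes back at 11.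

**Further compounds**
F1 | step 5 | 2-hydroxy-4-(methoxymethoxy)benzaldehyde | COCOc1ccc(C=O)c(O)c1
F2 | step 5 | methyl 2-[2,4-bis(methoxymethoxy)phenyl]acetate | COCOc1ccc(CC(=O)OC)c(OCOC)c1
F3 | step 5 | 3-[2,4-bis(methoxymethoxy)phenyl]-7-(methoxymethoxy)-2H-chromen-2-one | COCOc1ccc(C2=Cc3ccc(OCOC)cc3OC2=O)c(OCOC)c1
F4 | step 5 | 2-{(Z)-2-[2,4-bis(methoxymethoxy)phenyl]-3-hydroxyprop-1-en-1-yl}-5-(methoxymethoxy)phenol | COCOc1ccc(/C=C(\CO)c2ccc(OCOC)cc2OCOC)c(O)c1
F5 | step 7 | (3S)-3-[2,4-bis(methoxymethoxy)-3-(prop-2-en-1-yl)phenyl]-7-(methoxymethoxy)-8-(prop-2-en-1-yl)-3,4-dihydro-2H-chromene | C=CCc1c(OCOC)ccc([C@H]2COc3c(CC=C)c(OCOC)ccc3C2)c1OCOC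
F6 | step 6 | rac-(3S,4R)-3-[2,4-bis(methoxymethoxy)phenyl]-7-(methoxymethoxy)-3,4-dihydro-2H-chromen-4-ol (trans; one enantiomer drawn) | COCOc1ccc([C@H]2COc3cc(OCOC)ccc3[C@@H]2O)c(OCOC)c1
F7 | step 6 | 3-[2,4-bis(methoxymethoxy)phenyl]-7-(methoxymethoxy)-2,3-dihydro-4H-chromen-4-one (racemic, C3 labile) | COCOc1ccc(C2COc3cc(OCOC)ccc3C2=O)c(OCOC)c1
F8 | step 6 | (3S,4S)-3-[2,4-bis(methoxymethoxy)phenyl]-7-(methoxymethoxy)-3,4-dihydro-2H-chromen-4-ol (cis) | COCOc1ccc([C@H]2COc3cc(OCOC)ccc3[C@H]2O)c(OCOC)c1
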